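What I want to know is how far the two substrates part by the end of Wednesday's and Sunday's flasks.

1. the flask that ends with the higher excess of right-handed substrate over left-handed substrate among what is left of the two, or "neither" when 2 percentage points or less lies between them (Wednesday's / Sunday's / neither)
2. excess of right-handed substrate over left-handed substrate among what is left of the two at the end, Wednesday's
3. excess of right-handed substrate over left-handed substrate among what is left of the two at the end, Sunday's

the same everywhere: left-handed substrate 0.50 M; right-handed substrate 0.50 M
- cedar: coupling partner 0.72 M; run made earlier
- elm: coupling partner 1.1 M; run made earlier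
- oak: coupling partner 1.2 M; run made earlier
- Wednesday's: coupling partner 1.00 M; time 8.0 h
- Sunday's: coupling partner 1.50 M; time 8.0 h

| run | time / h | right-handed substrate / % | left-handed substrate / % |
|---|---|---|---|
| cedar | 0.333 | 30.6 | 29.9 |
| cedar | 0.667 | 25.5 | 25.1 |
| cedar | 1.00 | 22.3 | 22.6 |
| cedar | 2.00 | 17.3 | 17.7 |
| cedar | 4.00 | 14.1 | 14.0 |
| elm | 0.333 | 25.7 | 25.0 |
| elm | 0.667 | 19.1 | 18.3 |
| elm | 1.00 | 15.4 | 14.8 |
| elm | 2.00 | 8.4 | 8.5 |
| elm | 4.00 | 4.2 | 4.3 |
| oak | 0.333 | 24.1 | 24.1 |
| oak | 0.667 | 17.4 | 16.9 |
| oak | 1.00 | 12.7 | 12.5 |
| oak | 2.00 | 6.9 | 6.9 |
| oak | 4.00 | 3.2 | 3.0 |

(scatter of a reading: 0.3 percentage points)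

- coupling partner is single-handed; left-handed substrate and right-handed substrate are mirror images of each other, charged as a racemate, each of them at the stated concentration
- steps under discussion: right-handed substrate <-> achiral form; left-handed substrate <-> achiral form; coupling partner <-> dormant form; left-handed product <-> right-handed product; coupling partner + right-handed substrate -> right-handed product; coupling partner + left-handed substrate -> left-handed product; coupling partner -> decomposition product
- an excess is the difference of the two amounts in percent of their sum
- an excess is below zero if the other one leads
- the handed part of coupling partner does not stay in what it makes, so the products of the two hands are mirror images too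

Sunday's flask holds 1.50 of coupling partner per unit of the two substrates charged together, and this ratio, the cover, is the number I carry. I draw the substrate curve from both ends, taking each partner to consume one substrate. At the start, the elm run loses 49.3% of its charge by 0.333 h, a slope of about 1.48 h⁻¹. At the far end, the cedar run has a cover of 0.720, which makes coupling partner the limiting reagent and gives a level of 28.0% for what stays uncoupled, achiral form counted. The two substrates of the cedar run still fall, from 35.0% at 2.00 h to 28.1% at 4.00 h, and these readings leave out the achiral form, so they do not test that level.

Wednesday's cover is 1.00, so its level is zero. Using elm's slope, the starting line meets that level near 0.676 h, and a slow tail follows. Sunday's keeps a third of its partner. The hands stay together: oak's last readings differ by 0.2 percentage points, less than the scatter. I expect Sunday's to show slightly more excess, with the gap inside the margin.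

The forecast says 0.5% for Wednesday's, 1.2% for Sunday's, and neither, expecting “a small steady-state excess that scales with remaining partner”.

The flasks give 0.104% for Wednesday's and 0.711% for Sunday's, so the answer is neither.

    right-handed substrate ⇌ achiral form (K = 0.330, k = 0.0120 s⁻¹)
    left-handed substrate ⇌ achiral form (K = 0.330, k = 0.0120 s⁻¹)
    coupling partner ⇌ dormant form (K = 0.600, k = 7.70 × 10⁻⁴ s⁻¹)
    left-handed product ⇌ right-handed product (k = 6.50 × 10⁻⁴ s⁻¹)
    coupling partner + right-handed substrate → right-handed product (k = 5.40 × 10⁻⁴ M⁻¹ s⁻¹)
    coupling partner + left-handed substrate → left-handed product (k = 0.00110 M⁻¹ s⁻¹)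
    coupling partner → decomposition product (k = 1.10 × 10⁻⁶ s⁻¹)

In Wednesday's at 8.00 h, coupling uses right-handed substrate at 0.0020 of the rate of its forward step to the achiral form. That forward step has a half-life of 0.96 min, whereas coupling gives left-handed substrate 3.9 h. In Sunday's at 8.00 h, free, dormant and decomposed partner together make 33.4% of its charge, against 33.3% from the cover. A flask like Wednesday's with 0.25 M of partner has a cover of 0.250, hence a level of 75.0%, and at 8.00 h its two substrates and achiral form hold 75.0%.

(All runs were computed from invented constants, and the scatter is random.)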